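**Retrosynthetic overview** (core atoms numbered as in 6-oxabicyclo[3.2.1]octane: C1, C2, C3, C4, C5, O6, C7, C8)
1. The aryl ether is disconnected (Mitsunobu) to umbelliferone and an (E)-allylic alcohol, made from a terminal alkyne by Zr-catalysed methylalumination and formaldehyde capture. The side chain is carried as a silylalkyne because it survives peracid and the Lewis acid of the ether closure.
2. C2–OH comes from axial hydride addition to a C2 ketone. The oxolane ring (C1, C7, O6, C5, C8) is closed second, by capture of an O6=C7 oxocarbenium ion (MOM ether on O6) by the C1=C2 enol silane, forming C1–C7.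
3. C5–O6 comes from a C5 formyl group by Baeyer–Villiger oxidation with retention.
4. Feature on which the plan rests: in the carbocycle C1–C2–C3–C4–C5–C8 the chain-bearing C8 lies next to the quaternary, oxygenated C5 with the chain cis to O6, and the C2 oxygen is para to C5. This is the ortho/para pattern of a 2-silyloxy diene/methacrolein adduct, so the carbocycle is made first by an enantioselective Diels–Alder reaction forming C8–C5 and C3–C4.
5. The diene comes from 5-(trimethylsilyl)pent-4-yn-1-ol by oxidation, Wittig olefination and enol silylation.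

Key step: step 4

Assumption: the (S)-oxazaborolidinium catalyst is taken, from its usual pre-transition-state model for 2-substituted acroleins, to expose the Re face of the enal α-carbon; should the adduct prove antipodal, the (R)-catalyst is used instead.

**Step 1**
Reactants: 1 5-(trimethylsilyl)pent-4-yn-1-ol
Product: 2 5-(trimethylsilyl)pent-4-ynal
Conditions: (COCl)2, DMSO, CH2Cl2, −78 °C; Et3N, −78 → 0 °C
Reagents that add atoms: none
Why: Swern oxidation stops at the aldehyde and leaves the alkynylsilane untouched, and the aldehyde is used directly.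

**Step 2**
Reactants: 2 5-(trimethylsilyl)pent-4-ynal; 3 3-(triphenylphosphoranylidene)butan-2-one
Product: 4 (3E)-3-methyl-8-(trimethylsilyl)oct-3-en-7-yn-2-one
Conditions: toluene, 90 °C
Reagents that add atoms: none
Why: Wittig olefination with a ketone-stabilised, α-branched ylide should give the (E)-trisubstituted enone, with the acyl group trans to the chain.

**Step 3**
Reactants: 4 (3E)-3-methyl-8-(trimethylsilyl)oct-3-en-7-yn-2-one
Product: 5 tert-butyldimethyl{[(3E)-3-methyl-8-(trimethylsilyl)octa-1,3-dien-7-yn-2-yl]oxy}silane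
Conditions: TBSOTf, Et3N, CH2Cl2, −78 → 0 °C
Reagents that add atoms: tert-butyldimethylsilyl trifluoromethanesulfonate (TBSOTf), CC(C)(C)[Si](C)(C)OS(=O)(=O)C(F)(F)F
Why: Soft enolisation (silyl triflate/amine enol silylation) of the acetyl methyl group should give the cross-conjugated 2-silyloxy diene without disturbing the (E)-alkene.

**Step 4**
Reactants: 5 tert-butyldimethyl{[(3E)-3-methyl-8-(trimethylsilyl)octa-1,3-dien-7-yn-2-yl]oxy}silane; 6 methacrolein (2-methylprop-2-enal)
Product: 7 (1S,2R)-4-[(tert-butyldimethylsilyl)oxy]-1,3-dimethyl-2-[4-(trimethylsilyl)but-3-yn-1-yl]cyclohex-3-ene-1-carbaldehyde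
Conditions: (S)-tetrahydro-1-(2-methylphenyl)-3,3-diphenyl-1H,3H-pyrrolo[1,2-c][1,3,2]oxazaborole (20 mol %), HN(SO2CF3)2 (17 mol %), CH2Cl2, −78 → −40 °C; Et3N quench
Reagents that add atoms: none
Why: The catalyst-bound s-trans enal and the s-cis diene should combine in a concerted, asynchronous [4+2] cycloaddition in which the C3–C4 bond (diene CH2 terminus to the enal β-carbon) leads and the C8–C5 bond follows; the closest known reaction type is the oxazaborolidinium-catalysed enantioselective Diels–Alder reaction of 2-substituted acroleins with 2-silyloxy-1,3-dienes. The carbocycle (C1, C2, C3, C4, C5, C8) is closed by intermolecular cycloaddition, both σ bonds forming suprafacially on each partner, and the C1=C2 silyl enol ether is left where the ketone enolate is needed later. Regiochemistry follows from the diene donors: the 2-silyloxy group and the alkyl group on the C8 terminus both raise the coefficient at the CH2 terminus, so the formyl-bearing carbon becomes C5, para to C2 and next to C8. C8 is set relative to C5 by the (E)-geometry of the diene together with the endo orientation of the Lewis acid-bound formyl group, which places CHO cis to the chain. The absolute configuration of C5 is set by the catalyst: the formyl C–H···O contact holds the enal over one phenyl group of the (S)-oxazaborolidinium ion, so the diene adds to the exposed Re face of the α-carbon. The step needs regio-, endo- and enantioselectivity at once, secured respectively by the matched donor pattern, the acyclic diene (no bridge to force the formyl group exo) and the chiral cation.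

**Step 5**
Reactants: 7 (1S,2R)-4-[(tert-butyldimethylsilyl)oxy]-1,3-dimethyl-2-[4-(trimethylsilyl)but-3-yn-1-yl]cyclohex-3-ene-1-carbaldehyde
Product: 8 (1S,2R)-1,3-dimethyl-4-oxo-2-[4-(trimethylsilyl)but-3-yn-1-yl]cyclohexane-1-carbaldehyde (both C3 epimers)
Conditions: 1 M HCl, THF, 0 → 23 °C
Reagents that add atoms: none
Why: Acid hydrolysis of the silyl enol ether frees the ketone so that a peracid can be used next; the aldehyde cannot enolise, the alkynylsilane is acid-stable, and the epimer mixture at the ring carbon that becomes C1 is erased in step 8.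

**Step 6**
Reactants: 8 (1S,2R)-1,3-dimethyl-4-oxo-2-[4-(trimethylsilyl)but-3-yn-1-yl]cyclohexane-1-carbaldehyde
Product: 10 (3R,4S)-4-hydroxy-2,4-dimethyl-3-[4-(trimethylsilyl)but-3-yn-1-yl]cyclohexan-1-one, via keto formate 9 (not isolated)
Conditions: mCPBA (1.1 equiv), Na2HPO4, CH2Cl2, 0 → 23 °C; then NH3 (7 M in MeOH), 0 °C
Reagents that add atoms: 3-chloroperoxybenzoic acid (mCPBA), OOC(=O)c1cccc(Cl)c1
Why: In this Baeyer–Villiger oxidation the peracid should add to the aldehyde much faster than to the hindered ketone, and the tertiary carbon migrates with retention, which fixes C5–O6 cis to the chain; brief ammonolysis removes the formyl group without cleaving the C–Si bond of the alkyne.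

**Step 7**
Reactants: 10 (3R,4S)-4-hydroxy-2,4-dimethyl-3-[4-(trimethylsilyl)but-3-yn-1-yl]cyclohexan-1-one
Product: 11 (3R,4S)-4-(methoxymethoxy)-2,4-dimethyl-3-[4-(trimethylsilyl)but-3-yn-1-yl]cyclohexan-1-one
Conditions: MOMCl, i-Pr2NEt, n-Bu4NI (cat.), ClCH2CH2Cl, 50 °C
Reagents that add atoms: chloromethyl methyl ether (MOMCl), COCCl
Why: Iodide-assisted O-alkylation of the tertiary alcohol (acetal formation) places C7 on O6 as a latent oxocarbenium ion.

**Step 8**
Reactants: 11 (3R,4S)-4-(methoxymethoxy)-2,4-dimethyl-3-[4-(trimethylsilyl)but-3-yn-1-yl]cyclohexan-1-one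
Product: 12 {[(3R,4S)-4-(methoxymethoxy)-2,4-dimethyl-3-[4-(trimethylsilyl)but-3-yn-1-yl]cyclohex-1-en-1-yl]oxy}trimethylsilane
Conditions: i-Pr2NMgBr, Et2O, 23 °C; then TMSCl, Et3N, HMPA, 23 °C
Reagents that add atoms: chlorotrimethylsilane (TMSCl), C[Si](C)(C)Cl
Why: Thermodynamic enol silylation through equilibrating magnesium enolates should favour the more substituted C1=C2 enol silane, which restores the regiochemistry of the cycloadduct and removes the epimeric centre.

**Step 9**
Reactants: 12 {[(3R,4S)-4-(methoxymethoxy)-2,4-dimethyl-3-[4-(trimethylsilyl)but-3-yn-1-yl]cyclohex-1-en-1-yl]oxy}trimethylsilane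
Product: 13 (1R,5S,8R)-1,5-dimethyl-8-[4-(trimethylsilyl)but-3-yn-1-yl]-6-oxabicyclo[3.2.1]octan-2-one
Conditions: TMSOTf (0.3 equiv), 2,6-di-tert-butyl-4-methylpyridine (0.1 equiv), CH2Cl2, −78 → 0 °C
Reagents that add atoms: none
Why: In this intramolecular Mukaiyama-type alkylation TMSOTf removes methoxide from the MOM ether to give the O6=C7 oxocarbenium ion (or its covalent triflate), which C1 of the enol silane captures by axial attack to close the five-membered oxolane ring; the tether through O6 forces C7 onto the face of C1 cis to O6, so the quaternary C1 centre is set with its methyl group trans to the bridge, and TMSOTf is regenerated.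

**Step 10**
Reactants: 13 (1R,5S,8R)-1,5-dimethyl-8-[4-(trimethylsilyl)but-3-yn-1-yl]-6-oxabicyclo[3.2.1]octan-2-one
Product: 15 (1R,2R,5S,8R)-8-(but-3-yn-1-yl)-1,5-dimethyl-6-oxabicyclo[3.2.1]octan-2-ol, via silylalkyne alcohol 14 (not isolated)
Conditions: NaBH4, MeOH, −20 → 0 °C; then K2CO3, 23 °C
Reagents that add atoms: none
Why: In this borohydride reduction the small hydride should attack C2 axially, anti to the axial C1–C7 bond and past only axial hydrogens, giving the equatorial (2R) alcohol cis to C7; methanolic carbonate then protodesilylates the alkyne.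

**Step 11**
Reactants: 15 (1R,2R,5S,8R)-8-(but-3-yn-1-yl)-1,5-dimethyl-6-oxabicyclo[3.2.1]octan-2-ol
Product: 17 (1R,2R,5S,8R)-8-[(3E)-5-hydroxy-3-methylpent-3-en-1-yl]-1,5-dimethyl-6-oxabicyclo[3.2.1]octan-2-ol, via alkenylalane 16 (not isolated)
Conditions: Me3Al (4 equiv), Cp2ZrCl2 (25 mol %), ClCH2CH2Cl, 23 °C; evaporation; n-BuLi, THF, −78 °C; (CH2O)n, −78 → 23 °C
Reagents that add atoms: trimethylaluminium (Me3Al), C[Al](C)C; paraformaldehyde (as formaldehyde), C=O
Why: Zirconium-catalysed carboalumination adds methyl and aluminium syn across the alkyne with methyl on the internal carbon, and hydroxymethylation of the derived alanate with retention gives the (E)-allylic alcohol; the free hydroxyl is carried as its aluminium alkoxide.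

**Step 12**
Reactants: 17 (1R,2R,5S,8R)-8-[(3E)-5-hydroxy-3-methylpent-3-en-1-yl]-1,5-dimethyl-6-oxabicyclo[3.2.1]octan-2-ol; 18 umbelliferone (7-hydroxy-2H-chromen-2-one)
Product: 19 7-{[(2E)-5-[(1R,2R,5S,8R)-2-hydroxy-1,5-dimethyl-6-oxabicyclo[3.2.1]octan-8-yl]-3-methylpent-2-en-1-yl]oxy}-2H-chromen-2-one (CNP0178104.1)
Conditions: PPh3, DIAD, THF, 0 → 23 °C
Reagents that add atoms: none
Why: Mitsunobu etherification should couple the acidic phenol with the primary allylic alcohol only, since the secondary C2 alcohol next to the quaternary C1 is too hindered to be activated.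

**Compound list**
1 | 5-(trimethylsilyl)pent-4-yn-1-ol | C[Si](C)(C)C#CCCCO | starting material
2 | 5-(trimethylsilyl)pent-4-ynal | C[Si](C)(C)C#CCCC=O | intermediate
3 | 3-(triphenylphosphoranylidene)butan-2-one | CC(=O)C(C)=P(c1ccccc1)(c1ccccc1)c1ccccc1 | starting material
4 | (3E)-3-methyl-8-(trimethylsilyl)oct-3-en-7-yn-2-one | CC(=O)/C(C)=C/CCC#C[Si](C)(C)C | intermediate
5 | tert-butyldimethyl{[(3E)-3-methyl-8-(trimethylsilyl)octa-1,3-dien-7-yn-2-yl]oxy}silane | C=C(O[Si](C)(C)C(C)(C)C)/C(C)=C/CCC#C[Si](C)(C)C | intermediate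
6 | methacrolein (2-methylprop-2-enal) | CC(=C)C=O | starting material
7 | (1S,2R)-4-[(tert-butyldimethylsilyl)oxy]-1,3-dimethyl-2-[4-(trimethylsilyl)but-3-yn-1-yl]cyclohex-3-ene-1-carbaldehyde | C[Si](C)(C)C#CCC[C@@H]1C(C)=C(O[Si](C)(C)C(C)(C)C)CC[C@]1(C)C=O | intermediate
8 | (1S,2R)-1,3-dimethyl-4-oxo-2-[4-(trimethylsilyl)but-3-yn-1-yl]cyclohexane-1-carbaldehyde (C3 epimers) | C[Si](C)(C)C#CCC[C@@H]1C(C)C(=O)CC[C@]1(C)C=O | intermediate
9 | (1S,2R)-1,3-dimethyl-4-oxo-2-[4-(trimethylsilyl)but-3-yn-1-yl]cyclohexyl formate (C3 epimers) | C[Si](C)(C)C#CCC[C@@H]1C(C)C(=O)CC[C@]1(C)OC=O | intermediate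
10 | (3R,4S)-4-hydroxy-2,4-dimethyl-3-[4-(trimethylsilyl)but-3-yn-1-yl]cyclohexan-1-one (C2 epimers) | C[Si](C)(C)C#CCC[C@@H]1C(C)C(=O)CC[C@]1(C)O | intermediate
11 | (3R,4S)-4-(methoxymethoxy)-2,4-dimethyl-3-[4-(trimethylsilyl)but-3-yn-1-yl]cyclohexan-1-one (C2 epimers) | C[Si](C)(C)C#CCC[C@@H]1C(C)C(=O)CC[C@]1(C)OCOC | intermediate
12 | {[(3R,4S)-4-(methoxymethoxy)-2,4-dimethyl-3-[4-(trimethylsilyl)but-3-yn-1-yl]cyclohex-1-en-1-yl]oxy}trimethylsilane | C[Si](C)(C)C#CCC[C@@H]1C(C)=C(O[Si](C)(C)C)CC[C@]1(C)OCOC | intermediate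
13 | (1R,5S,8R)-1,5-dimethyl-8-[4-(trimethylsilyl)but-3-yn-1-yl]-6-oxabicyclo[3.2.1]octan-2-one | C[Si](C)(C)C#CCC[C@@H]1[C@]2(C)CO[C@@]1(C)CCC2=O | intermediate
14 | (1R,2R,5S,8R)-1,5-dimethyl-8-[4-(trimethylsilyl)but-3-yn-1-yl]-6-oxabicyclo[3.2.1]octan-2-ol | C[Si](C)(C)C#CCC[C@@H]1[C@]2(C)CO[C@@]1(C)CC[C@H]2O | intermediate
15 | (1R,2R,5S,8R)-8-(but-3-yn-1-yl)-1,5-dimethyl-6-oxabicyclo[3.2.1]octan-2-ol | C#CCC[C@@H]1[C@]2(C)CO[C@@]1(C)CC[C@H]2O | intermediate
16 | dimethyl{(1E)-4-[(1R,2R,5S,8R)-2-[(dimethylalumanyl)oxy]-1,5-dimethyl-6-oxabicyclo[3.2.1]octan-8-yl]-2-methylbut-1-en-1-yl}alumane | C[Al](C)/C=C(\C)CC[C@@H]1[C@]2(C)CO[C@@]1(C)CC[C@H]2O[Al](C)C | intermediate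
17 | (1R,2R,5S,8R)-8-[(3E)-5-hydroxy-3-methylpent-3-en-1-yl]-1,5-dimethyl-6-oxabicyclo[3.2.1]octan-2-ol | C/C(=C\CO)CC[C@@H]1[C@]2(C)CO[C@@]1(C)CC[C@H]2O | intermediate
18 | umbelliferone (7-hydroxy-2H-chromen-2-one) | O=c1ccc2ccc(O)cc2o1 | starting material
19 | 7-{[(2E)-5-[(1R,2R,5S,8R)-2-hydroxy-1,5-dimethyl-6-oxabicyclo[3.2.1]octan-8-yl]-3-methylpent-2-en-1-yl]oxy}-2H-chromen-2-one | C/C(=C\COc1ccc2ccc(=O)oc2c1)CC[C@@H]1[C@]2(C)CO[C@@]1(C)CC[C@H]2O | target

**Total step count:** 12. **Longest linear sequence:** 12 steps (1 → 19); the route is fully linear, with 3, 6 and 18 entering as commercial reagents.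

**Steps most likely to fail**

Step 9 (oxolane closure). The oxocarbenium ion may not be captured by C1: the MOM ether may ionise at the wrong oxygen, the enol silane may be protodesilylated, or the endo-type trajectory onto C7 may be too strained, so that ketone 11 is returned or intermolecular methoxymethylation takes over. The fallback sets out from keto formate 9 (isolated after the peracid stage of step 6) and returns at 13. It delivers C7 at the formate oxidation level, so that ring closure becomes an exo attack on a carbonyl group. Thermodynamic silylation of 9 (TMSCl, NaI, Et3N, MeCN) would give the enol silane formate F1. TiCl4 in CH2Cl2 at −78 °C would convert it into the trichlorotitanium enolate, which adds to the neighbouring formate carbonyl in a Claisen-type 5-exo-trig closure and, after work-up, gives the bridged keto lactol F2. Ionic hydrogenation (Et3SiH, BF3·OEt2, CH2Cl2, −78 → −20 °C) would then remove the anomeric hydroxyl to give 13.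

Step 4 (key cycloaddition). Enantiofacial discrimination by the chiral cation may be insufficient for this more substituted diene, or acid-induced loss of the silyl dienol ether may compete with cycloaddition. The fallback sets out from 5 and 6 and returns at 8. A racemic cycloaddition promoted by Me2AlCl (CH2Cl2, −78 °C) would give the racemic cis cycloadduct F3. Condensation with (1R,2R)-N,N′-dimethyl-1,2-diphenylethane-1,2-diamine (4 Å molecular sieves, CH2Cl2) would give two diastereomeric imidazolidines, separable on base-washed silica. The imidazolidine of the (1S,2R) aldehyde F4 would be hydrolysed with 1 M HCl in THF, which frees the aldehyde and cleaves the enol ether together to give 8.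

Step 8 (regioselective enol silylation). Proton transfer under the equilibrating conditions may leave part of the material as the less substituted C2=C3 enol silane, which would close onto C3 in step 9 and give a constitutional isomer. The fallback sets out from 7 and returns at 12. It stores the regiochemistry of the cycloadduct as a C1 bromide before the enol ether is lost. NBS (NaHCO3, THF, −78 → 0 °C) would convert 7 into the bromo keto aldehyde F5. Baeyer–Villiger oxidation as in step 6 (the α-bromo ketone is inert to peracid) would give the bromo keto formate F6, and acid hydrolysis (aq. HCl, THF) the bromo hydroxy ketone F7. Methoxymethylation under acidic conditions (CH2(OMe)2, P2O5, CHCl3) would give the bromo MOM ether F8; base is avoided throughout to prevent dehydrobromination. Zn dust with TMSCl (TMEDA, Et2O) would then reduce the C–Br bond to the zinc enolate, which is silylated on oxygen to give 12 as a single regioisomer.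

**Further compounds**
F1 | step 9 | (1S,2R)-1,3-dimethyl-4-(trimethylsilyloxy)-2-[4-(trimethylsilyl)but-3-yn-1-yl]cyclohex-3-en-1-yl formate | C[Si](C)(C)C#CCC[C@@H]1C(C)=C(O[Si](C)(C)C)CC[C@]1(C)OC=O
F2 | step 9 | (1R,5S,8R)-7-hydroxy-1,5-dimethyl-8-[4-(trimethylsilyl)but-3-yn-1-yl]-6-oxabicyclo[3.2.1]octan-2-one (both C7 epimers) | C[Si](C)(C)C#CCC[C@@H]1[C@]2(C)C(O)O[C@@]1(C)CCC2=O
F3 | step 4 | rac-(1S,2R)-4-[(tert-butyldimethylsilyl)oxy]-1,3-dimethyl-2-[4-(trimethylsilyl)but-3-yn-1-yl]cyclohex-3-ene-1-carbaldehyde (racemate, relative configuration shown) | C[Si](C)(C)C#CCC[C@@H]1C(C)=C(O[Si](C)(C)C(C)(C)C)CC[C@]1(C)C=O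
F4 | step 4 | (4R,5R)-2-{(1S,2S)-4-[(tert-butyldimethylsilyl)oxy]-1,3-dimethyl-2-[4-(trimethylsilyl)but-3-yn-1-yl]cyclohex-3-en-1-yl}-1,3-dimethyl-4,5-diphenylimidazolidine | C[Si](C)(C)C#CCC[C@@H]1C(C)=C(O[Si](C)(C)C(C)(C)C)CC[C@]1(C)C1N(C)[C@H](c2ccccc2)[C@@H](c2ccccc2)N1C
F5 | step 8 | (1S,2S)-3-bromo-1,3-dimethyl-4-oxo-2-[4-(trimethylsilyl)but-3-yn-1-yl]cyclohexane-1-carbaldehyde (C3 epimers) | C[Si](C)(C)C#CCC[C@@H]1C(C)(Br)C(=O)CC[C@]1(C)C=O
F6 | step 8 | (1S,2S)-3-bromo-1,3-dimethyl-4-oxo-2-[4-(trimethylsilyl)but-3-yn-1-yl]cyclohexyl formate (C3 epimers) | C[Si](C)(C)C#CCC[C@@H]1C(C)(Br)C(=O)CC[C@]1(C)OC=O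
F7 | step 8 | (3S,4S)-2-bromo-4-hydroxy-2,4-dimethyl-3-[4-(trimethylsilyl)but-3-yn-1-yl]cyclohexan-1-one (C2 epimers) | C[Si](C)(C)C#CCC[C@@H]1C(C)(Br)C(=O)CC[C@]1(C)O
F8 | step 8 | (3S,4S)-2-bromo-4-(methoxymethoxy)-2,4-dimethyl-3-[4-(trimethylsilyl)but-3-yn-1-yl]cyclohexan-1-one (C2 epimers) | C[Si](C)(C)C#CCC[C@@H]1C(C)(Br)C(=O)CC[C@]1(C)OCOC
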